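**Plan**
1. Retrosynthesis: each 2-aminoimidazole is cut at its two ring C–N bonds back to a chloroacetyl group plus Boc-guanidine, and each amide C–N bond back to a CH2N3/CH2OH/CO2Me arm plus 2-(trichloroacetyl)pyrrole.
2. Next the cyclobutane bond between the two ring carbons that carry the CH2N arms is cut, giving a (3S,4S)-3,4-disubstituted hexanedioate; its two ester carbons are then rejoined as the C=C of a cyclohexene.
3. Enabling feature: the two exocyclic CH2N carbons can stand at the ester level, so the ring carbons they sit on are the two α-carbons of an adipate. The four cyclobutane carbons plus these two carbons are the six ring carbons of a trans-4,5-disubstituted cyclohexene (cleave C4=C5, join C3 to C6).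
4. Forward order: six-membered ring (bought) → open chain (ozonolysis) → four-membered ring (oxidative bis-enolate coupling) → two pyrrole amides → the two imidazole rings last.
5. Stereochemistry: the two imidazole-bearing centres come unchanged from (1S,2S)-cyclohex-4-ene-1,2-dicarboxylic acid. The two CH2N-bearing centres arise in the ring closure, trans to their neighbours, and are secured by base equilibration of the esters against the two fixed ketal-bearing centres.

Key step: step 5

Remark on the chemistry: (1S,2S)-cyclohex-4-ene-1,2-dicarboxylic acid 1 is assumed to be purchasable as the single enantiomer; if not, it is the saponified Diels–Alder adduct of buta-1,3-diene with a dimenthyl fumarate.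

Step 1
Reactants: 1 (1S,2S)-cyclohex-4-ene-1,2-dicarboxylic acid
Product: 3 (1S,2S)-N1,N2-dimethoxy-N1,N2-dimethylcyclohex-4-ene-1,2-dicarboxamide, via diacid dichloride 2 (not isolated)
Conditions: (COCl)2, N,N-dimethylformamide (cat.), CH2Cl2, 0 °C to rt; evaporate; MeNHOMe·HCl, pyridine, CH2Cl2, 0 °C to rt
Reagents that add atoms: N,O-dimethylhydroxylamine hydrochloride, CNOC.Cl; oxalyl chloride, O=C(Cl)C(Cl)=O (supplies only the chlorine of 2)
Why: Acid chloride formation and amidation (Weinreb amide synthesis); pyridine at 0 °C should not form a ketene, so the trans (1S,2S) centres stay untouched.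

Step 2
Reactants: 3 (1S,2S)-N1,N2-dimethoxy-N1,N2-dimethylcyclohex-4-ene-1,2-dicarboxamide
Product: 5 1,1'-[(1S,2S)-cyclohex-4-ene-1,2-diyl]bis(2-chloroethan-1-one), via dilithium tetrahedral bis-adduct 4 (not isolated)
Conditions: ICH2Cl (3 equiv), MeLi·LiBr (2.8 equiv, added slowly), THF, −78 °C; 1 M aq. HCl quench at −78 °C
Reagents that add atoms: chloroiodomethane, ClCI
Why: Carbenoid homologation of a Weinreb amide: LiCH2Cl, made in Barbier mode by iodine–lithium exchange, adds once because the chelated tetrahedral adduct survives until the quench, so neither over-addition nor enolisation of the α-stereocentres is expected.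

Step 3
Reactants: 5 1,1'-[(1S,2S)-cyclohex-4-ene-1,2-diyl]bis(2-chloroethan-1-one)
Product: 6 (4S,5S)-4,5-bis(2-chloro-1,1-dimethoxyethyl)cyclohex-1-ene
Conditions: HC(OMe)3, MeOH, p-TsOH·H2O (5 mol %), 40 °C; Et3N quench
Reagents that add atoms: trimethyl orthoformate, COC(OC)OC
Why: Acid-catalysed ketalisation with orthoformate as water scavenger, standard for α-haloketones; it masks the ketones and makes the two stereocentres non-enolisable for all later basic steps.

Step 4
Reactants: 6 (4S,5S)-4,5-bis(2-chloro-1,1-dimethoxyethyl)cyclohex-1-ene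
Product: 7 dimethyl (3S,4S)-3,4-bis(2-chloro-1,1-dimethoxyethyl)hexanedioate
Conditions: O3, NaOH (5 equiv, 2.5 M in MeOH), CH2Cl2, −78 °C; then cold aq. NH4Cl
Reagents that add atoms: ozone, [O-][O+]=O; methanol, CO
Why: Ozonolysis in methanolic NaOH converts both alkene carbons directly into methyl esters; the ketals, the chlorides and the two stereocentres (now β to the esters) should be inert.

Step 5
Reactants: 7 dimethyl (3S,4S)-3,4-bis(2-chloro-1,1-dimethoxyethyl)hexanedioate
Product: 9 dimethyl (1S,2S,3R,4R)-3,4-bis(2-chloro-1,1-dimethoxyethyl)cyclobutane-1,2-dicarboxylate, via dilithium bis-enolate 8 (not isolated)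
Conditions: LiN(i-Pr)2 (2.3 equiv), THF, −78 °C (7 added slowly to the base); CuBr2 (2.5 equiv, in DMF), −78 °C to rt, 0.01 M; aq. NH4Cl work-up; then NaOMe (0.3 equiv), MeOH, rt
Reagents that add atoms: none
Why: LiN(i-Pr)2 removes one hydrogen from each ester CH2 (C2 and C5 of 7) to give bis-enolate 8, and two equivalents of divalent copper bromide take away two electrons: the first oxidation (or α-bromination) turns C2 into an α-ester radical (or electrophile) that is captured by the enolate carbon C5, and the second CuBr2 oxidises the resulting ester ketyl, so the C2–C5 bond forms with net loss of two electrons. The closest known reaction type is the intramolecular oxidative coupling of diester bis-enolates with divalent copper halides or I2, which turns adipates into trans-cyclobutane-1,2-dicarboxylates. The four-membered ring closes in the 4-exo mode (radical addition to the enolate C=C, or 4-exo-tet displacement if the α-bromo ester is the intermediate). The two new stereocentres are controlled by the two ketal-bearing centres carried from 1: each ester should end trans to its bulky neighbour, and because only the ester-bearing carbons can epimerise, NaOMe should convert any cis isomer into the all-trans diester without risk to the absolute configuration. The step needs enolisation at C2/C5 only, which is secured because the ketal carbons carry no hydrogen and the chlorides are neopentyl-type. It also needs ring closure to win over Dieckmann condensation and intermolecular coupling, which is secured by adding 7 to excess base (an ester enolate is no acyl acceptor), by the two vicinal branches at C3/C4 that hold the chain ends close, and by dilution.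

Step 6
Reactants: 9 dimethyl (1S,2S,3R,4R)-3,4-bis(2-chloro-1,1-dimethoxyethyl)cyclobutane-1,2-dicarboxylate
Product: 10 [(1R,2R,3S,4S)-3,4-bis(2-chloro-1,1-dimethoxyethyl)cyclobutane-1,2-diyl]dimethanol
Conditions: LiBH4 (4 equiv), MeOH (4 equiv), THF, 0 °C to rt
Reagents that add atoms: none
Why: Borohydride reduction of the methyl esters to primary alcohols; the hindered chlorides and the ketals should survive, and the ring centres are no longer epimerisable afterwards.

Step 7
Reactants: 10 [(1R,2R,3S,4S)-3,4-bis(2-chloro-1,1-dimethoxyethyl)cyclobutane-1,2-diyl]dimethanol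
Product: 11 (1R,2R,3S,4S)-1,2-bis(azidomethyl)-3,4-bis(2-chloro-1,1-dimethoxyethyl)cyclobutane
Conditions: PPh3, DIAD, (PhO)2P(O)N3, THF, 0 °C to rt
Reagents that add atoms: diphenylphosphoryl azide, [N-]=[N+]=NP(=O)(Oc1ccccc1)Oc1ccccc1
Why: Mitsunobu azidation of the two primary alcohols; the trans relation of the arms rules out cyclic ether formation, which would need a trans-fused 3-oxabicyclo[3.2.0]heptane.

Step 8
Reactants: 11 (1R,2R,3S,4S)-1,2-bis(azidomethyl)-3,4-bis(2-chloro-1,1-dimethoxyethyl)cyclobutane; 12 2-(trichloroacetyl)pyrrole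
Product: 14 N,N'-{[(1R,2R,3S,4S)-3,4-bis(2-chloro-1,1-dimethoxyethyl)cyclobutane-1,2-diyl]bis(methylene)}bis(1H-pyrrole-2-carboxamide), via diamine 13 (not isolated)
Conditions: PMe3, THF, rt, then H2O; then 12 (2.2 equiv), Et3N, MeCN, rt
Reagents that add atoms: 12 2-(trichloroacetyl)pyrrole, O=C(c1ccc[nH]1)C(Cl)(Cl)Cl
Why: Staudinger reduction followed by haloform-type acyl transfer from the trichloromethyl ketone, the usual way to attach a pyrrole-2-carbonyl group to a primary amine; the hindered chlorides should not alkylate the amine at room temperature.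

Step 9
Reactants: 14 N,N'-{[(1R,2R,3S,4S)-3,4-bis(2-chloro-1,1-dimethoxyethyl)cyclobutane-1,2-diyl]bis(methylene)}bis(1H-pyrrole-2-carboxamide)
Product: 15 N,N'-{[(1R,2R,3S,4S)-3,4-bis(chloroacetyl)cyclobutane-1,2-diyl]bis(methylene)}bis(1H-pyrrole-2-carboxamide)
Conditions: TFA/H2O (9:1), CH2Cl2, 0 °C to rt
Reagents that add atoms: water, O
Why: Acid hydrolysis of the dimethyl ketals; the acylated pyrroles should tolerate the acid, and any epimerisation α to the ketones can only return to the all-trans isomer because the neighbouring CH2N-bearing centres are fixed.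

Step 10
Reactants: 15 N,N'-{[(1R,2R,3S,4S)-3,4-bis(chloroacetyl)cyclobutane-1,2-diyl]bis(methylene)}bis(1H-pyrrole-2-carboxamide); 16 N-Boc-guanidine
Product: 17 di-tert-butyl 4,4'-[(1S,2S,3R,4R)-3,4-bis{[(1H-pyrrole-2-carbonyl)amino]methyl}cyclobutane-1,2-diyl]bis(2-amino-1H-imidazole-1-carboxylate)
Conditions: 16 (8 equiv), NaI (0.2 equiv), DMF, rt, 48 h
Reagents that add atoms: 16 tert-butyl carbamimidoylcarbamate, CC(C)(C)OC(=O)NC(N)=N
Why: Cyclocondensation of an α-haloketone with Boc-guanidine (N-alkylation, ring closure onto the ketone, dehydration) should give the 2-amino-1-Boc-imidazole with the cyclobutane carbon on C4; excess 16 takes up the HCl.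

Step 11
Reactants: 17 di-tert-butyl 4,4'-[(1S,2S,3R,4R)-3,4-bis{[(1H-pyrrole-2-carbonyl)amino]methyl}cyclobutane-1,2-diyl]bis(2-amino-1H-imidazole-1-carboxylate)
Product: 18 N,N'-{[(1R,2R,3S,4S)-3,4-bis(2-amino-1H-imidazol-5-yl)cyclobutane-1,2-diyl]bis(methylene)}bis(1H-pyrrole-2-carboxamide) (CNP0598529.1)
Conditions: TFA/CH2Cl2 (1:1), rt; evaporate; basic ion-exchange resin to the free base
Reagents that add atoms: none
Why: Acidolytic Boc removal (loss of tert-butyl cation, then decarboxylation) should free both aminoimidazoles without touching amides or stereocentres.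

**Compound list**
1 | (1S,2S)-cyclohex-4-ene-1,2-dicarboxylic acid | OC(=O)[C@H]1CC=CC[C@@H]1C(=O)O | starting material
2 | (1S,2S)-cyclohex-4-ene-1,2-dicarbonyl dichloride | ClC(=O)[C@H]1CC=CC[C@@H]1C(=O)Cl | intermediate (not isolated)
3 | (1S,2S)-N1,N2-dimethoxy-N1,N2-dimethylcyclohex-4-ene-1,2-dicarboxamide | CON(C)C(=O)[C@H]1CC=CC[C@@H]1C(=O)N(C)OC | intermediate
4 | dilithium bis(alkoxide) from double addition of LiCH2Cl to 3 (tetrahedral bis-adduct, new carbinol centres undefined) | [Li+].[Li+].CON(C)C([O-])(CCl)[C@H]1CC=CC[C@@H]1C([O-])(CCl)N(C)OC | intermediate (not isolated)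
5 | 1,1'-[(1S,2S)-cyclohex-4-ene-1,2-diyl]bis(2-chloroethan-1-one) | ClCC(=O)[C@H]1CC=CC[C@@H]1C(=O)CCl | intermediate
6 | (4S,5S)-4,5-bis(2-chloro-1,1-dimethoxyethyl)cyclohex-1-ene | COC(CCl)(OC)[C@H]1CC=CC[C@@H]1C(CCl)(OC)OC | intermediate
7 | dimethyl (3S,4S)-3,4-bis(2-chloro-1,1-dimethoxyethyl)hexanedioate | COC(=O)C[C@H](C(CCl)(OC)OC)[C@H](CC(=O)OC)C(CCl)(OC)OC | intermediate
8 | dilithium bis-enolate of 7 (enolate geometry undefined) | [Li+].[Li+].COC([O-])=C[C@H](C(CCl)(OC)OC)[C@H](C=C([O-])OC)C(CCl)(OC)OC | intermediate (not isolated)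
9 | dimethyl (1S,2S,3R,4R)-3,4-bis(2-chloro-1,1-dimethoxyethyl)cyclobutane-1,2-dicarboxylate (all-trans) | COC(CCl)(OC)[C@H]1[C@H](C(=O)OC)[C@@H](C(=O)OC)[C@@H]1C(CCl)(OC)OC | intermediate
10 | [(1R,2R,3S,4S)-3,4-bis(2-chloro-1,1-dimethoxyethyl)cyclobutane-1,2-diyl]dimethanol | COC(CCl)(OC)[C@H]1[C@H](CO)[C@@H](CO)[C@@H]1C(CCl)(OC)OC | intermediate
11 | (1R,2R,3S,4S)-1,2-bis(azidomethyl)-3,4-bis(2-chloro-1,1-dimethoxyethyl)cyclobutane | COC(CCl)(OC)[C@H]1[C@H](CN=[N+]=[N-])[C@@H](CN=[N+]=[N-])[C@@H]1C(CCl)(OC)OC | intermediate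
12 | 2-(trichloroacetyl)pyrrole (2,2,2-trichloro-1-(1H-pyrrol-2-yl)ethan-1-one) | O=C(c1ccc[nH]1)C(Cl)(Cl)Cl | starting material
13 | [(1R,2R,3S,4S)-3,4-bis(2-chloro-1,1-dimethoxyethyl)cyclobutane-1,2-diyl]dimethanamine | COC(CCl)(OC)[C@H]1[C@H](CN)[C@@H](CN)[C@@H]1C(CCl)(OC)OC | intermediate (not isolated)
14 | N,N'-{[(1R,2R,3S,4S)-3,4-bis(2-chloro-1,1-dimethoxyethyl)cyclobutane-1,2-diyl]bis(methylene)}bis(1H-pyrrole-2-carboxamide) | COC(CCl)(OC)[C@H]1[C@H](CNC(=O)c2ccc[nH]2)[C@@H](CNC(=O)c2ccc[nH]2)[C@@H]1C(CCl)(OC)OC | intermediate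
15 | N,N'-{[(1R,2R,3S,4S)-3,4-bis(chloroacetyl)cyclobutane-1,2-diyl]bis(methylene)}bis(1H-pyrrole-2-carboxamide) | ClCC(=O)[C@H]1[C@H](CNC(=O)c2ccc[nH]2)[C@@H](CNC(=O)c2ccc[nH]2)[C@@H]1C(=O)CCl | intermediate
16 | N-Boc-guanidine (tert-butyl carbamimidoylcarbamate) | CC(C)(C)OC(=O)NC(N)=N | starting material
17 | di-tert-butyl 4,4'-[(1S,2S,3R,4R)-3,4-bis{[(1H-pyrrole-2-carbonyl)amino]methyl}cyclobutane-1,2-diyl]bis(2-amino-1H-imidazole-1-carboxylate) | CC(C)(C)OC(=O)n1cc(nc1N)[C@H]1[C@H](CNC(=O)c2ccc[nH]2)[C@@H](CNC(=O)c2ccc[nH]2)[C@@H]1c1cn(C(=O)OC(C)(C)C)c(N)n1 | intermediate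
18 | N,N'-{[(1R,2R,3S,4S)-3,4-bis(2-amino-1H-imidazol-5-yl)cyclobutane-1,2-diyl]bis(methylene)}bis(1H-pyrrole-2-carboxamide) (all-trans) | Nc1ncc([C@H]2[C@H](CNC(=O)c3ccc[nH]3)[C@@H](CNC(=O)c3ccc[nH]3)[C@@H]2c2cnc(N)[nH]2)[nH]1 | target

**Totals**
Total step count: 11. Longest linear sequence: 11 steps (from 1).

**Steps most likely to fail**

Step 5. Closure of the strained four-membered ring may lose to intermolecular coupling, to Dieckmann condensation of a mono-enolate, or to α-bromination that is not followed by ring closure. Fallback (carbene ring contraction in place of oxidative coupling), setting out from 7 and returning at 9: KOt-Bu (1.1 equiv, THF, 0 °C) should give the Dieckmann keto ester methyl (4S,5R)-4,5-bis(2-chloro-1,1-dimethoxyethyl)-2-oxocyclopentane-1-carboxylate F1 (one product, since 7 is C2-symmetric). Its dianion (LiN(i-Pr)2, 2.1 equiv, −78 °C) should be acylated at the ring CH2 by 2,2,2-trifluoroethyl trifluoroacetate to give methyl 4,5-bis(2-chloro-1,1-dimethoxyethyl)-2-oxo-3-(trifluoroacetyl)cyclopentane-1-carboxylate F2. Detrifluoroacetylative Regitz diazo transfer (MeSO2N3, Et3N, H2O, MeCN) should then give methyl 3-diazo-4,5-bis(2-chloro-1,1-dimethoxyethyl)-2-oxocyclopentane-1-carboxylate F3. Irradiation of F3 in MeOH should trigger Wolff ring contraction: the ester-bearing carbon migrates to the carbene carbon, which makes the same C–C bond, and the ketene is trapped as the methyl ester. The same NaOMe equilibration then gives 9.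

Step 10. The double annulation may stall after the first imidazole, or be diverted by alkylation of a second guanidine nitrogen or of an amide nitrogen at the hindered chloroketones. Fallback (α-aminoketone plus cyanamide in place of haloketone plus guanidine), setting out from 15 and returning at 18, so that step 11 is not needed: NaN(CHO)2 in MeCN should displace both chlorides to give the bis(diformylamide) N,N'-{[(1R,2R,3S,4S)-3,4-bis[(diformylamino)acetyl]cyclobutane-1,2-diyl]bis(methylene)}bis(1H-pyrrole-2-carboxamide) F4. HCl in MeOH should remove the formyl groups to give the bis(α-aminoketone) dihydrochloride N,N'-{[(1R,2R,3S,4S)-3,4-bis(aminoacetyl)cyclobutane-1,2-diyl]bis(methylene)}bis(1H-pyrrole-2-carboxamide) dihydrochloride F5. Cyanamide in water at pH 4.5 and 95 °C should then condense F5 directly to 18.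

Step 9. Ionisation of the ketal is slowed by the adjacent chlorine, so the acid strength needed may degrade the pyrrole amides before hydrolysis is complete. Fallback (reordering so that the acid meets no pyrrole), setting out from 11 and returning at 17: 11 would be hydrolysed with aqueous acid (2 M HCl, THF, 40 °C; aqueous, to avoid an azide–ketone Schmidt reaction) to 1,1'-[(1S,2S,3R,4R)-3,4-bis(azidomethyl)cyclobutane-1,2-diyl]bis(2-chloroethan-1-one) F6. Condensation with 16 as in step 10 should give di-tert-butyl 4,4'-[(1S,2S,3R,4R)-3,4-bis(azidomethyl)cyclobutane-1,2-diyl]bis(2-amino-1H-imidazole-1-carboxylate) F7. PMe3/H2O should reduce F7 to di-tert-butyl 4,4'-[(1S,2S,3R,4R)-3,4-bis(aminomethyl)cyclobutane-1,2-diyl]bis(2-amino-1H-imidazole-1-carboxylate) F8, which is acylated at once with 12 (Et3N, MeCN) to give 17.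

**Further compounds**
F1 | step 5 | methyl (4S,5R)-4,5-bis(2-chloro-1,1-dimethoxyethyl)-2-oxocyclopentane-1-carboxylate (C1 epimers) | COC(=O)C1C(=O)C[C@H](C(CCl)(OC)OC)[C@H]1C(CCl)(OC)OC
F2 | step 5 | methyl 4,5-bis(2-chloro-1,1-dimethoxyethyl)-2-oxo-3-(trifluoroacetyl)cyclopentane-1-carboxylate (ketal-bearing centres as in F1) | COC(=O)C1C(=O)C(C(=O)C(F)(F)F)[C@H](C(CCl)(OC)OC)[C@H]1C(CCl)(OC)OC
F3 | step 5 | methyl 3-diazo-4,5-bis(2-chloro-1,1-dimethoxyethyl)-2-oxocyclopentane-1-carboxylate (ketal-bearing centres as in F1) | COC(=O)C1C(=O)C(=[N+]=[N-])[C@H](C(CCl)(OC)OC)[C@H]1C(CCl)(OC)OC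
F4 | step 10 | N,N'-{[(1R,2R,3S,4S)-3,4-bis[(diformylamino)acetyl]cyclobutane-1,2-diyl]bis(methylene)}bis(1H-pyrrole-2-carboxamide) | O=CN(C=O)CC(=O)[C@H]1[C@H](CNC(=O)c2ccc[nH]2)[C@@H](CNC(=O)c2ccc[nH]2)[C@@H]1C(=O)CN(C=O)C=O
F5 | step 10 | N,N'-{[(1R,2R,3S,4S)-3,4-bis(aminoacetyl)cyclobutane-1,2-diyl]bis(methylene)}bis(1H-pyrrole-2-carboxamide) dihydrochloride | NCC(=O)[C@H]1[C@H](CNC(=O)c2ccc[nH]2)[C@@H](CNC(=O)c2ccc[nH]2)[C@@H]1C(=O)CN.Cl.Cl
F6 | step 9 | 1,1'-[(1S,2S,3R,4R)-3,4-bis(azidomethyl)cyclobutane-1,2-diyl]bis(2-chloroethan-1-one) | ClCC(=O)[C@H]1[C@H](CN=[N+]=[N-])[C@@H](CN=[N+]=[N-])[C@@H]1C(=O)CCl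
F7 | step 9 | di-tert-butyl 4,4'-[(1S,2S,3R,4R)-3,4-bis(azidomethyl)cyclobutane-1,2-diyl]bis(2-amino-1H-imidazole-1-carboxylate) | CC(C)(C)OC(=O)n1cc(nc1N)[C@H]1[C@H](CN=[N+]=[N-])[C@@H](CN=[N+]=[N-])[C@@H]1c1cn(C(=O)OC(C)(C)C)c(N)n1
F8 | step 9 | di-tert-butyl 4,4'-[(1S,2S,3R,4R)-3,4-bis(aminomethyl)cyclobutane-1,2-diyl]bis(2-amino-1H-imidazole-1-carboxylate) | CC(C)(C)OC(=O)n1cc(nc1N)[C@H]1[C@H](CN)[C@@H](CN)[C@@H]1c1cn(C(=O)OC(C)(C)C)c(N)n1
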